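**Retrosynthetic overview**
1. Elemacarmanin ⇒ its 15-deoxy precursor; the C15–O bond is made last by allylic C–H hydroxylation of the C5 isopropenyl group.
2. Key disconnection C8–O: the 8-O-acyl ester is formed directly from a C8 ketone and unprotected 2-(hydroxymethyl)acrylic acid (ketone → diazoalkane → ester); this step sets C8.
3. C7 acrylate and C6–OH ⇒ an α,β-epoxy ketone: C6–O comes from nucleophilic epoxidation, and reductive opening gives the C7 enolate, which adds to methyl 3-nitroacrylate (an α-acrylate cation equivalent).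
4. Epoxy ketone ⇒ enone ⇒ (1R,5R)-verbenone: vinyl cuprate addition sets C10, and Lewis-acid cleavage of the cyclobutane releases the C5 isopropenyl group.
5. Rings: the cyclohexane is the six-membered ring of the pinane bicycle and is never built; the cyclobutane is opened in the second step, and the only ring formed later is the transient epoxide.

Assumption: (1R,5R)-(+)-verbenone (1) is bought as such (a catalogue compound, one oxidation away from bulk (+)-α-pinene). Atom labels follow elemane numbering: C10 quaternary ring carbon, C5 ring carbon with the C3 side chain, C6 carbinol carbon, C7 ring carbon with the acrylate, C8 acyloxy carbon, C9 ring CH2, C15 the allylic CH2OH carbon.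

**Route**

Step 1
Reactants: 1 (1R,5R)-(+)-verbenone; 2 vinylmagnesium bromide
Product: 3 (1R,4S,5S)-4-ethenyl-4,6,6-trimethylbicyclo[3.1.1]heptan-2-one
Conditions: 2 (1.5 equiv), CuBr·SMe2 (10 mol %), THF, −40 → −20 °C; then 1 M HCl
Reagents that add atoms: none
Why: Copper-catalysed conjugate (1,4-) addition to the β-methyl enone, in which the vinyl group enters from the face away from the gem-dimethyl bridge and so fixes the quaternary centre C10 with its methyl cis to the future isopropenyl group.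

Step 2
Reactants: 3 (1R,4S,5S)-4-ethenyl-4,6,6-trimethylbicyclo[3.1.1]heptan-2-one
Product: 4 (4S,5S)-5-ethenyl-5-methyl-4-(prop-1-en-2-yl)cyclohex-1-en-1-yl acetate
Conditions: BF3·OEt2, Zn(OAc)2 (cat.), Ac2O, 0 → 23 °C
Reagents that add atoms: acetic anhydride, CC(=O)OC(C)=O
Why: Lewis-acid-induced fragmentation of the cyclobutane bond lying α,β to the ketone (retro-Michael-type ring opening) gives a tertiary cation that loses a methyl proton to form the isopropenyl group and a regiodefined enolate that is trapped as the enol acetate; C5 and C10 are untouched, so the trans vinyl/isopropenyl relationship of 3 is carried over.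

Step 3
Reactants: 4 (4S,5S)-5-ethenyl-5-methyl-4-(prop-1-en-2-yl)cyclohex-1-en-1-yl acetate
Product: 6 (4S,5S)-5-ethenyl-5-methyl-4-(prop-1-en-2-yl)cyclohex-2-en-1-one, via lithium enolate 5 (not isolated)
Conditions: MeLi (2.1 equiv), THF, 0 °C; then N-tert-butylbenzenesulfinimidoyl chloride, −78 °C
Reagents that add atoms: none
Why: Mukaiyama dehydrogenation: the enolate released regiospecifically from the enol acetate is sulfenylated at C7 and undergoes syn-elimination at −78 °C, and because only C6 carries β-hydrogens a single enone results.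

Step 4
Reactants: 6 (4S,5S)-5-ethenyl-5-methyl-4-(prop-1-en-2-yl)cyclohex-2-en-1-one
Product: 7 (1R,4S,5S,6R)-4-ethenyl-4-methyl-5-(prop-1-en-2-yl)-7-oxabicyclo[4.1.0]heptan-2-one
Conditions: 30% aq. H2O2, NaOH (0.2 equiv), MeOH, 0 °C
Reagents that add atoms: hydrogen peroxide, OO
Why: Weitz–Scheffer nucleophilic epoxidation; hydroperoxide adds to C6 anti to the adjacent C5 isopropenyl group (and to the pseudo-axial C10 methyl), which sets the C6–O bond α.

Step 5
Reactants: 8 methyl acrylate
Product: 10 methyl (E)-3-nitroprop-2-enoate, via iodonitro ester 9 (not isolated)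
Conditions: I2, N2O4, Et2O, 0 °C; then NaOAc, Et2O, 23 °C
Reagents that add atoms: dinitrogen tetroxide, [O-][N+](=O)[N+](=O)[O-]
Why: Nitro-iodination of the acrylate (addition of nitryl iodide) followed by acetate-induced dehydroiodination gives the thermodynamically preferred (E)-nitroalkene.

Step 6
Reactants: 7 (1R,4S,5S,6R)-4-ethenyl-4-methyl-5-(prop-1-en-2-yl)-7-oxabicyclo[4.1.0]heptan-2-one; 10 methyl (E)-3-nitroprop-2-enoate
Product: 13 methyl 2-[(1S,2R,3S,4S)-4-ethenyl-2-hydroxy-4-methyl-6-oxo-3-(prop-1-en-2-yl)cyclohexyl]prop-2-enoate, via samarium enolate 11 (not isolated), via nitro ester adduct 12 (not isolated)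
Conditions: SmI2 (2.0 equiv), THF, −78 °C; then 10, −78 °C; AcOH, −78 °C; then Et3N, 0 °C
Reagents that add atoms: none
Why: Two single-electron transfers from divalent samarium cleave the Cα–O bond of the epoxy ketone (C6 keeps its oxygen and configuration) to give the regiodefined C7 enolate 11, which undergoes Michael addition to the nitroalkene at the carbon β to the nitro group, anti to the C6 alkoxide (C7 is in any case epimerisable to this equatorial arrangement), and E1cB loss of nitrous acid from 12 unveils the α-substituted acrylate.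

Step 7
Reactants: 14 ethyl 2-(hydroxymethyl)prop-2-enoate
Product: 15 2-(hydroxymethyl)prop-2-enoic acid
Conditions: LiOH·H2O, THF–H2O, 0 °C; then 1 M HCl to pH 2
Reagents that add atoms: lithium hydroxide, [Li+].[OH-]
Why: Ester saponification at 0 °C, mild enough to leave the acrylate double bond and the free hydroxyl untouched.

Step 8
Reactants: 13 methyl 2-[(1S,2R,3S,4S)-4-ethenyl-2-hydroxy-4-methyl-6-oxo-3-(prop-1-en-2-yl)cyclohexyl]prop-2-enoate; 15 2-(hydroxymethyl)prop-2-enoic acid
Product: 18 (1S,2S,3R,4S,5S)-5-ethenyl-3-hydroxy-2-(3-methoxy-3-oxoprop-1-en-2-yl)-5-methyl-4-(prop-1-en-2-yl)cyclohexyl 2-(hydroxymethyl)prop-2-enoate, via N-silylhydrazone 16 (not isolated), via diazoalkane 17 (not isolated)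
Conditions: (TBSNH)2, Sc(OTf)3 (1 mol %), CH2Cl2, 23 °C, evaporate; PhIF2, 2-chloropyridine, CH2Cl2, −78 °C; then 15 (2 equiv), −78 → 23 °C
Reagents that add atoms: none
Why: Proposed new method: ketone 13 is converted in one flask into the C8 ester by condensation to the N-silylhydrazone 16, hypervalent-iodine dehydrogenation to the non-stabilised diazoalkane 17 and protonation by acid 15; the acid can reach the trigonal diazo carbon only from the equatorial α face (the β face is screened by the axial C10 methyl), which places N2+ axial, and the carboxylate of the contact ion pair, already on the α face, displaces N2 with inversion, so the new C8–O bond ends equatorial (8α, trans to the C7 side chain, cis to the C6 hydroxyl) without hydride reduction, protecting group or activating agent; the closest known reaction is the esterification of carboxylic acids with diazoalkanes generated in situ from N-silylhydrazones (Furrow–Myers), which has not been used to create a ring carbinol stereocentre under substrate control on a hindered, polyfunctional cyclohexanone or with an unprotected hydroxy acrylic acid.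

Step 9
Reactants: 18 (1S,2S,3R,4S,5S)-5-ethenyl-3-hydroxy-2-(3-methoxy-3-oxoprop-1-en-2-yl)-5-methyl-4-(prop-1-en-2-yl)cyclohexyl 2-(hydroxymethyl)prop-2-enoate
Product: 19 elemacarmanin, (1S,2S,3R,4R,5S)-5-ethenyl-3-hydroxy-4-(3-hydroxyprop-1-en-2-yl)-2-(3-methoxy-3-oxoprop-1-en-2-yl)-5-methylcyclohexyl 2-(hydroxymethyl)prop-2-enoate
Conditions: SeO2 (0.3 equiv), t-BuOOH (3 equiv), CH2Cl2, 23 °C
Reagents that add atoms: tert-butyl hydroperoxide, CC(C)(C)OO
Why: Riley allylic oxidation with catalytic SeO2 (ene reaction then [2,3]-sigmatropic shift) attacks only the electron-rich 1,1-disubstituted isopropenyl alkene and prefers its methyl group over the tertiary C5–H, while the vinyl group (no allylic hydrogen) and the two acrylates (electron-poor) are inert; no stereocentre is touched.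

**Compound list**
1 | (1R,5R)-(+)-verbenone, (1R,5R)-4,6,6-trimethylbicyclo[3.1.1]hept-3-en-2-one | CC1=CC(=O)[C@@H]2C[C@H]1C2(C)C | starting material
2 | vinylmagnesium bromide | C=C[Mg]Br | starting material
3 | (1R,4S,5S)-4-ethenyl-4,6,6-trimethylbicyclo[3.1.1]heptan-2-one | C=C[C@]1(C)CC(=O)[C@@H]2C[C@H]1C2(C)C | intermediate
4 | (4S,5S)-5-ethenyl-5-methyl-4-(prop-1-en-2-yl)cyclohex-1-en-1-yl acetate | C=C[C@]1(C)CC(OC(C)=O)=CC[C@H]1C(C)=C | intermediate
5 | lithium (4S,5S)-5-ethenyl-5-methyl-4-(prop-1-en-2-yl)cyclohex-1-en-1-olate | C=C[C@]1(C)CC([O-])=CC[C@H]1C(C)=C.[Li+] | intermediate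
6 | (4S,5S)-5-ethenyl-5-methyl-4-(prop-1-en-2-yl)cyclohex-2-en-1-one | C=C[C@]1(C)CC(=O)C=C[C@H]1C(C)=C | intermediate
7 | (1R,4S,5S,6R)-4-ethenyl-4-methyl-5-(prop-1-en-2-yl)-7-oxabicyclo[4.1.0]heptan-2-one | C=C[C@]1(C)CC(=O)[C@@H]2O[C@@H]2[C@H]1C(C)=C | intermediate
8 | methyl acrylate | C=CC(=O)OC | starting material
9 | methyl 2-iodo-3-nitropropanoate (racemic) | COC(=O)C(I)C[N+](=O)[O-] | intermediate
10 | methyl (E)-3-nitroprop-2-enoate | COC(=O)/C=C/[N+](=O)[O-] | intermediate
11 | bis(diiodosamarium) (3R,4S,5S)-5-ethenyl-5-methyl-4-(prop-1-en-2-yl)cyclohex-1-ene-1,3-diolate (samarium enolate and C6 alkoxide) | C=C[C@]1(C)CC(O[Sm](I)I)=C[C@H](O[Sm](I)I)[C@H]1C(C)=C | intermediate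
12 | methyl 2-[(1S,2R,3S,4S)-4-ethenyl-2-hydroxy-4-methyl-6-oxo-3-(prop-1-en-2-yl)cyclohexyl]-3-nitropropanoate (both epimers at C2 of the propanoate) | C=C[C@]1(C)CC(=O)[C@@H](C(C[N+](=O)[O-])C(=O)OC)[C@H](O)[C@H]1C(C)=C | intermediate
13 | methyl 2-[(1S,2R,3S,4S)-4-ethenyl-2-hydroxy-4-methyl-6-oxo-3-(prop-1-en-2-yl)cyclohexyl]prop-2-enoate | C=C[C@]1(C)CC(=O)[C@@H](C(=C)C(=O)OC)[C@H](O)[C@H]1C(C)=C | intermediate
14 | ethyl 2-(hydroxymethyl)prop-2-enoate | CCOC(=O)C(=C)CO | starting material
15 | 2-(hydroxymethyl)prop-2-enoic acid | OCC(=C)C(=O)O | intermediate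
16 | methyl 2-[(1R,2R,3S,4S)-6-[2-(tert-butyldimethylsilyl)hydrazinylidene]-4-ethenyl-2-hydroxy-4-methyl-3-(prop-1-en-2-yl)cyclohexyl]prop-2-enoate (C=N geometry not defined) | C=C[C@]1(C)CC(=NN[Si](C)(C)C(C)(C)C)[C@@H](C(=C)C(=O)OC)[C@H](O)[C@H]1C(C)=C | intermediate
17 | methyl 2-[(1R,2R,3S,4S)-6-diazo-4-ethenyl-2-hydroxy-4-methyl-3-(prop-1-en-2-yl)cyclohexyl]prop-2-enoate | C=C[C@]1(C)CC(=[N+]=[N-])[C@@H](C(=C)C(=O)OC)[C@H](O)[C@H]1C(C)=C | intermediate
18 | (1S,2S,3R,4S,5S)-5-ethenyl-3-hydroxy-2-(3-methoxy-3-oxoprop-1-en-2-yl)-5-methyl-4-(prop-1-en-2-yl)cyclohexyl 2-(hydroxymethyl)prop-2-enoate | C=C[C@]1(C)C[C@H](OC(=O)C(=C)CO)[C@@H](C(=C)C(=O)OC)[C@H](O)[C@H]1C(C)=C | intermediate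
19 | elemacarmanin, (1S,2S,3R,4R,5S)-5-ethenyl-3-hydroxy-4-(3-hydroxyprop-1-en-2-yl)-2-(3-methoxy-3-oxoprop-1-en-2-yl)-5-methylcyclohexyl 2-(hydroxymethyl)prop-2-enoate | C=C[C@]1(C)C[C@H](OC(=O)C(=C)CO)[C@@H](C(=C)C(=O)OC)[C@H](O)[C@H]1C(=C)CO | target

**Step count**
Total: 9 steps. Longest linear sequence: 7 steps (steps 1, 2, 3, 4, 6, 8, 9 from 1); steps 5 and 7 are one-step reagent preparations.

**Three steps most likely to fail**

Step 8 (the proposed new ketone-to-ester step). The axial diazonium ion pair may lose N2 and a β-hydrogen to give cyclohexenes, the proton transfer may not be fully face-selective, and the hydrazone N–H may add to the neighbouring acrylate. The fallback uses known chemistry, sets out from 13 and comes back at 18. Bulky-hydride reduction of 13 (LiAlH(OtBu)3, THF, −78 °C, equatorial attack) gives the axial 8β-alcohol methyl 2-[(1R,2R,3S,4S,6R)-4-ethenyl-2,6-dihydroxy-4-methyl-3-(prop-1-en-2-yl)cyclohexyl]prop-2-enoate F1, which is used at once. Mitsunobu esterification (PPh3, DIAD, acrylic acid, toluene, 0 °C) inverts the less encumbered C8 carbinol to (1S,2S,3R,4S,5S)-5-ethenyl-3-hydroxy-2-(3-methoxy-3-oxoprop-1-en-2-yl)-5-methyl-4-(prop-1-en-2-yl)cyclohexyl prop-2-enoate F2. A Morita–Baylis–Hillman reaction of the only α-unsubstituted acrylate (aq. formaldehyde, DABCO, 1,4-dioxane, 23 °C) then gives 18.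

Step 6 (reductive epoxide opening, Michael addition, nitrite loss in one flask). The samarium enolate may be protonated or fragment before it adds, and the C6 alkoxide may lactonise onto the new ester. The fallback sets out from 6 and comes back at 13, forming the C7–C bond by cross-coupling instead. α-Iodination (I2, pyridine, CH2Cl2) gives (4S,5S)-5-ethenyl-2-iodo-5-methyl-4-(prop-1-en-2-yl)cyclohex-2-en-1-one F3. Stille coupling with methyl 2-(tributylstannyl)prop-2-enoate (Pd2(dba)3, AsPh3, CuI, NMP, 23 °C) gives methyl 2-[(3S,4S)-4-ethenyl-4-methyl-6-oxo-3-(prop-1-en-2-yl)cyclohex-1-en-1-yl]prop-2-enoate F4. Weitz–Scheffer epoxidation of the enone (H2O2, NaOH, MeOH, 0 °C) gives methyl 2-[(1R,4S,5S,6R)-4-ethenyl-4-methyl-2-oxo-5-(prop-1-en-2-yl)-7-oxabicyclo[4.1.0]heptan-1-yl]prop-2-enoate F5. SmI2 in THF–MeOH at −78 °C cleaves the C7–O bond and protonates C7 to the equatorial epimer, giving 13.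

Step 9 (late allylic hydroxylation). Over-oxidation to the enal or attack at C5–H would lower the yield at the last stage. The fallback sets out from 18 and comes back at 19 by a Schenck ene reaction instead of selenium chemistry. Photooxygenation (O2, hν, tetraphenylporphyrin, CH2Cl2, 0 °C) gives (1S,2S,3R,4R,5S)-5-ethenyl-4-(3-hydroperoxyprop-1-en-2-yl)-3-hydroxy-2-(3-methoxy-3-oxoprop-1-en-2-yl)-5-methylcyclohexyl 2-(hydroxymethyl)prop-2-enoate F6, in which the double bond has shifted into the former methyl group to give the same connectivity. Reduction with PPh3 gives 19.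

**Further compounds**
F1 | step 8 | methyl 2-[(1R,2R,3S,4S,6R)-4-ethenyl-2,6-dihydroxy-4-methyl-3-(prop-1-en-2-yl)cyclohexyl]prop-2-enoate | C=C[C@]1(C)C[C@@H](O)[C@@H](C(=C)C(=O)OC)[C@H](O)[C@H]1C(C)=C
F2 | step 8 | (1S,2S,3R,4S,5S)-5-ethenyl-3-hydroxy-2-(3-methoxy-3-oxoprop-1-en-2-yl)-5-methyl-4-(prop-1-en-2-yl)cyclohexyl prop-2-enoate | C=C[C@]1(C)C[C@H](OC(=O)C=C)[C@@H](C(=C)C(=O)OC)[C@H](O)[C@H]1C(C)=C
F3 | step 6 | (4S,5S)-5-ethenyl-2-iodo-5-methyl-4-(prop-1-en-2-yl)cyclohex-2-en-1-one | C=C[C@]1(C)CC(=O)C(I)=C[C@H]1C(C)=C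
F4 | step 6 | methyl 2-[(3S,4S)-4-ethenyl-4-methyl-6-oxo-3-(prop-1-en-2-yl)cyclohex-1-en-1-yl]prop-2-enoate | C=C[C@]1(C)CC(=O)C(C(=C)C(=O)OC)=C[C@H]1C(C)=C
F5 | step 6 | methyl 2-[(1R,4S,5S,6R)-4-ethenyl-4-methyl-2-oxo-5-(prop-1-en-2-yl)-7-oxabicyclo[4.1.0]heptan-1-yl]prop-2-enoate | C=C[C@]1(C)CC(=O)[C@]2(C(=C)C(=O)OC)O[C@@H]2[C@H]1C(C)=C
F6 | step 9 | (1S,2S,3R,4R,5S)-5-ethenyl-4-(3-hydroperoxyprop-1-en-2-yl)-3-hydroxy-2-(3-methoxy-3-oxoprop-1-en-2-yl)-5-methylcyclohexyl 2-(hydroxymethyl)prop-2-enoate | C=C[C@]1(C)C[C@H](OC(=O)C(=C)CO)[C@@H](C(=C)C(=O)OC)[C@H](O)[C@H]1C(=C)COO
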